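## Structural features

The target is a depside: ring A and ring B share no atoms and are joined only by one ester, from the C1 carboxyl carbon of ring A to the oxygen on C1' of ring B. Ring A is pentasubstituted (C2 hydroxyl, C3 formyl, C4 methoxy, C6 methyl, C5–H the only free position), and ring B is hexasubstituted (C1' ester oxygen, C2' methyl, C3' carboxyl, C4' hydroxyl, C5' formyl, C6' hydroxyl). The target has no stereocentre, so none are adjacent; the only sp3 centres of the route (the contiguous C1', C2', C3' of a dihydro ring B) are transient. Fragile groups are the aryl ester (cleaved by alkoxides, able to shift to the neighbouring C6' oxygen), the two ortho-hydroxy aldehydes (condensation with enolates, over-reduction) and the β-resorcylic acid of ring B (decarboxylation on heating or in strong acid). The real difficulty is the ester itself: its carbonyl has two ortho substituents and its oxygen sits on a fully substituted ring between a methyl group and a second hydroxyl. Acylating a ring B phenol would therefore need activation of a hindered acid and a choice between O1' and O6'. The plan exploits that ring B is a 5-acyloxyorsellinate: C3'–C4'–C5' with the C3' carboxyl is an acetoacetate, and C6'–C1'–C2' with the oxygen on C1' and the methyl on C2' is a 2-acyloxybut-2-enoate. Ring B can thus be built by a Michael–Claisen annulation around an ester that already exists, and C5' is formylated afterwards.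

## Logic of the disconnections

**19 from 18.** The two benzylic C–O bonds are cut (ether oxygen on C2 of ring A, carboxyl oxygen on C3' of ring B). The free β-resorcylic acid and the ring A phenol are the most delicate functions, so one reduction releases both at the very end. Nothing skeletal is gained, but every earlier step runs on a neutral, lipophilic substrate. The forward step must remove two benzyl groups without reducing two formyl groups or touching the aryl ester.

**18 from 16 (through 17).** The C5'–CHO bond is cut and the ring A aldehyde is returned to its acetal. C5' is the only unsubstituted carbon of ring B and derives from a carbon that cannot carry a formyl group through an enolate annulation. Ring B becomes a resorcinol with a single free position, so regiochemistry is not in question. The forward step needs a phenoxide-directed formylation that spares the ester, and the acetal must be opened only after C5' is blocked.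

**16 from 14.** Two hydrogens are added back at C1' and C2'. This converts the aromatic ring into a cyclohexane-1,3-dione that enolate chemistry can assemble. The forward dehydrogenation must not leave a halogen on C5' or on ring A and must keep the acyloxy group on C1'.

**14 from 11 and 12 (through 13).** The C5'–C6' bond (retro-Claisen) and the C2'–C3' bond (retro-Michael) are cut. The ring falls into a three-carbon nucleophile (C3'–C4'–C5') and a three-carbon electrophile (C6'–C1'–C2') that already carries the ester oxygen on C1'. A hexasubstituted ring is reduced to two acyclic pieces, and the crowded ester never has to be made by acylating a phenol. The forward step must attack the enoate β-carbon and the methyl ester and leave the aroyl carbonyl alone.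

**11 from 9 (through 10), and 9 from 8.** The C1'=C2' double bond is traced to a secondary alcohol and that to a ketone. The ketone is kept because it is what makes the future C1' electrophilic in the preceding substitution. The forward steps must reduce the ketone beside two esters and then eliminate water without acyl shift.

**8 from 6 and 7.** The bond between the ester oxygen and the future C1' is cut, not the acyl–oxygen bond. The carboxylate acts as nucleophile at an sp3 carbon, so the di-ortho-substituted acid never needs activation. This gives a ring A carboxylate and a four-carbon commercial piece. The forward step needs the carboxylate as a dry salt, because the acetal does not tolerate the free-acid work-up.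

**6 from 5.** The O–CH3 bond of the ring A methyl ester is cut. Dealkylation at the methyl carbon avoids attack at the shielded carbonyl and delivers the salt directly.

**5 from 4, and 4 from 3.** The acetal C–O bonds and the benzyl ether bond are cut. Both groups protect ring A against enolates, hydride and base, and the benzyl group adds steric cover to the ester carbonyl.

**3 from 2.** The C3–CHO bond is cut. C3 is the only carbon ortho to the free hydroxyl, so a phenoxide-directed formylation has one possible site.

**2 from 1.** The O–CH3 bond at C4 is cut. The hydrogen-bonded C2 hydroxyl distinguishes the two phenols of 1, and 1 is commercial.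

## Other disconnections considered

**Alternative 1:** The cut runs through ring A (C2–C3, C4–C5 and C1–C2, plus C5–C6 in the preceding rearrangement), with the ester already in place.
- Forward step: the ring B phenol tert-butyl 4,6-bis(benzyloxy)-3-hydroxy-2-methylbenzoate A1 would be acylated to the diazo ketone 4,6-bis(benzyloxy)-3-(tert-butoxycarbonyl)-2-methylphenyl 5-diazo-3-methyl-4-oxopent-2-enoate A2. Irradiation of A2 with the siloxyalkyne (3,3-diethoxyprop-1-ynyloxy)triisopropylsilane A3 would trigger Wolff rearrangement, [2+2] addition, four-electron ring opening and six-electron closure to the depside A4.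
- In favour: the cascade is neutral and pericyclic, and ketene/ynol ether polarity fixes the regiochemistry. Ring A appears with its formyl carbon placed, so no formylation regiochemistry arises on ring A; here it is better than the chosen plan, which relies on a directed formylation. The ester is made from an unhindered alkenoic acid, which is at least the equal of the chosen substitution at sp3 carbon. No redox adjustment follows ring formation, which is better than the chosen plan.
- Against: A1 is the hexasubstituted ring B in all but the formyl group and must be made first, including the O1'/O6' discrimination the chosen plan avoids. A2 is a diazo compound and the key step is photochemical, both poor for safety and scale. A3 is sensitive and takes several steps. After A4, silyl removal, selective 4-O-methylation, debenzylation, C5' formylation and two acid deprotections remain.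
- Comparison: on structure it solves ring A elegantly but leaves ring B, the harder ring, to classical chemistry. Late C5' formylation is needed in both plans (equal). On step economy it should be clearly longer, roughly by half again.

**Alternative 2:** The cut is C1'–C2' and C3'–C4' of ring B.
- Forward step: the diene 4-methoxy-2,4-bis(trimethylsilyloxy)buta-1,3-dien-1-yl 2-(benzyloxy)-3-(dimethoxymethyl)-4-methoxy-6-methylbenzoate A5 would add to benzyl but-2-ynoate A6, and loss of the C4' methoxy group from the adduct would aromatize it to A7.
- In favour: it shares the chosen idea of growing ring B around the existing ester. It gives the arene directly at the right oxidation level, so reduction, dehydration and dehydrogenation disappear; on paper it is about three steps shorter, which is better than the chosen plan. Diene polarization sets the regiochemistry.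
- Against: making A5 needs double enol silylation of a 4-acyloxyacetoacetate with strong base, where 1,2-acyl shift of the Chan rearrangement type competes. A5 is moisture-sensitive and carries an acid-labile acetal, which rules out Lewis acid acceleration. A6 is a sluggish dienophile because of its β-methyl group. The new C1'–C2' bond joins two substituted carbons, so heating must outrun diene decomposition.
- Comparison: the end game is the same, since A7 is the dimethyl acetal analogue of 16 (equal). Mechanistically it depends on a thermally demanding cycloaddition of a fragile diene, whereas the chosen plan uses stepwise anionic reactions of a class established for dihydroorsellinates. It is the most serious competitor.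

**Alternative 3:** The cut is C1–C6 of ring A.
- Forward step: the aryl triketide 4,6-bis(benzyloxy)-3-(tert-butoxycarbonyl)-2-methylphenyl 3,5,7-trioxooctanoate A8 (an ester of A1) would fold by aldol addition of chain carbon 2 to the carbon 7 ketone, dehydration and enolization to the aryl orsellinate A9.
- In favour: it is biomimetic and uses a simple acyclic precursor. Ester formation with an unhindered acyl donor is easier than any hindered coupling, which is equal to or better than the chosen plan. Ring A needs no protecting group during ring formation.
- Against: Claisen and pyrone modes of cyclization compete and expel the aryloxide, so the depside bond is at risk in the key step, and the substrate does not control the choice of mode. After A9, ring A still needs selective 4-O-methylation and C3 formylation (C3 against C5) beside an electron-rich ring B, and ring B still needs formylation. A1 is required here as well.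
- Comparison: all decoration of ring A is postponed to the most complex intermediate, whereas the chosen plan fixes it early on 1 under control of the free C2 hydroxyl. It should be longer and less selective.

Key step: step 9

Remark on the chemistry: the ring A formyl group is carried as a cyclic 1,3-dioxolane and not as an open-chain dimethyl acetal. An acetal on this electron-rich ring is very acid-labile; the cyclic form recloses after reversible opening in anhydrous acid (step 10) and tolerates base-treated silica. The atom mapping of 11, 12 and 14 was checked (acetoacetate C2 becomes C3', C4 becomes C5'; enoate C3 becomes C2', C1 becomes C6') and needed no correction. Primed locants are also used for the future ring B atoms in acyclic compounds.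

## Route

Step 1
Reactants: 1 methyl orsellinate (methyl 2,4-dihydroxy-6-methylbenzoate)
Product: 2 methyl 2-hydroxy-4-methoxy-6-methylbenzoate
Conditions: MeI (1.05 equiv), K2CO3, acetone, reflux
Reagents that add atoms: iodomethane, CI
Why: Williamson O-methylation; the C2 hydroxyl is hydrogen-bonded to the ester carbonyl and less acidic, so one equivalent of MeI should alkylate only the C4 hydroxyl.

Step 2
Reactants: 2 methyl 2-hydroxy-4-methoxy-6-methylbenzoate
Product: 3 methyl 3-formyl-2-hydroxy-4-methoxy-6-methylbenzoate
Conditions: MgCl2, Et3N, (CH2O)n, MeCN, reflux; 1 M HCl work-up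
Reagents that add atoms: formaldehyde (as paraformaldehyde), C=O
Why: Casnati–Skattebøl ortho-formylation; the magnesium phenoxide delivers formaldehyde to C3, the only free carbon ortho to the phenoxide, and a second formaldehyde oxidizes the benzylic alkoxide by hydride transfer. C5 is para to the phenoxide and should not react.

Step 3
Reactants: 3 methyl 3-formyl-2-hydroxy-4-methoxy-6-methylbenzoate
Product: 4 methyl 2-(benzyloxy)-3-formyl-4-methoxy-6-methylbenzoate
Conditions: BnBr, K2CO3, DMF, 60 °C
Reagents that add atoms: benzyl bromide, BrCc1ccccc1
Why: Williamson ether synthesis on an acidic, doubly hydrogen-bonded phenol, which needs a polar aprotic solvent and gentle heating. The benzyl group later shields the ester carbonyl and leaves together with the benzyl ester.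

Step 4
Reactants: 4 methyl 2-(benzyloxy)-3-formyl-4-methoxy-6-methylbenzoate
Product: 5 methyl 2-(benzyloxy)-3-(1,3-dioxolan-2-yl)-4-methoxy-6-methylbenzoate
Conditions: HOCH2CH2OH, TsOH·H2O (cat.), PhMe, reflux (Dean–Stark); Et3N quench
Reagents that add atoms: ethylene glycol, OCCO
Why: acid-catalysed acetalization driven by azeotropic removal of water; the di-ortho-substituted methyl ester should not transesterify. The product is handled on base-treated silica only.

Step 5
Reactants: 5 methyl 2-(benzyloxy)-3-(1,3-dioxolan-2-yl)-4-methoxy-6-methylbenzoate
Product: 6 potassium 2-(benzyloxy)-3-(1,3-dioxolan-2-yl)-4-methoxy-6-methylbenzoate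
Conditions: KOSiMe3 (1.1 equiv), THF, reflux; evaporate, triturate with Et2O
Reagents that add atoms: potassium trimethylsilanolate, C[Si](C)(C)[O-].[K+]
Why: silanolate cleavage of a methyl ester; attack at the O-methyl carbon (SN2 dealkylation) is indifferent to the two ortho substituents that block the carbonyl. The dry potassium carboxylate is obtained without any acidification, which the acetal would not survive.

Step 6
Reactants: 6 potassium 2-(benzyloxy)-3-(1,3-dioxolan-2-yl)-4-methoxy-6-methylbenzoate; 7 methyl 2-chloroacetoacetate (methyl 2-chloro-3-oxobutanoate)
Product: 8 methyl 2-[2-(benzyloxy)-3-(1,3-dioxolan-2-yl)-4-methoxy-6-methylbenzoyloxy]-3-oxobutanoate (racemic)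
Conditions: DMF, 25 °C; neutral aqueous work-up
Reagents that add atoms: none
Why: SN2 O-alkylation of a carboxylate by a doubly activated α-chloro-β-keto ester, the reaction used to make 2-acyloxyacetoacetates. The depside C–O bond is formed from the alkyl side, so the hindered carbonyl is never attacked; the new centre at the future C1' is racemic and is erased in step 8.

Step 7
Reactants: 8 methyl 2-[2-(benzyloxy)-3-(1,3-dioxolan-2-yl)-4-methoxy-6-methylbenzoyloxy]-3-oxobutanoate
Product: 9 methyl 2-[2-(benzyloxy)-3-(1,3-dioxolan-2-yl)-4-methoxy-6-methylbenzoyloxy]-3-hydroxybutanoate (mixture of diastereomers, racemic)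
Conditions: NaBH4, MeOH/THF, −40 °C; pH 7 phosphate buffer
Reagents that add atoms: none
Why: borohydride reduction of an activated ketone beside two esters; low temperature and the hindered aroyl group should suppress 1,2-acyl shift to the new hydroxyl. The new stereocentre is not controlled and both centres vanish in step 8.

Step 8
Reactants: 9 methyl 2-[2-(benzyloxy)-3-(1,3-dioxolan-2-yl)-4-methoxy-6-methylbenzoyloxy]-3-hydroxybutanoate
Product: 11 methyl 2-[2-(benzyloxy)-3-(1,3-dioxolan-2-yl)-4-methoxy-6-methylbenzoyloxy]but-2-enoate (E/Z mixture), via secondary mesylate 10 (not isolated)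
Conditions: MsCl, Et3N, CH2Cl2, 0 °C; then DBU, 25 °C
Reagents that add atoms: none
Why: mesylation followed by E1cB elimination, as in the dehydration of threonine esters to dehydrobutyrine esters; the C–H between ester and acyloxy group is acidic enough for DBU. The mesyl group of 10 is lost again and either alkene isomer serves in step 9.

Step 9
Reactants: 11 methyl 2-[2-(benzyloxy)-3-(1,3-dioxolan-2-yl)-4-methoxy-6-methylbenzoyloxy]but-2-enoate; 12 benzyl acetoacetate (benzyl 3-oxobutanoate)
Product: 14 benzyl 5-[2-(benzyloxy)-3-(1,3-dioxolan-2-yl)-4-methoxy-6-methylbenzoyloxy]-6-methyl-2,4-dioxocyclohexane-1-carboxylate (diastereomer mixture), via acyclic Michael adduct 13 (not isolated)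
Conditions: 12 (1.2 equiv), KOC(CH3)3 (1.2 equiv), t-BuOH/THF, 0 °C; add 11, 25 °C; then KOC(CH3)3 (1.0 equiv), 50 °C; AcOH (2.2 equiv), −20 °C; cold pH 6 buffer, rapid extraction
Reagents that add atoms: none
Why: Michael–Claisen [3+3] annulation, the reaction type that converts acetoacetates and crotonates into dihydroorsellinates. The potassium enolate of 12 should add through its central carbon to the β-carbon of 11 (bond C2'–C3'), and protonation of the resulting ester enolate gives 13, in which the enol ester of 11 has become an ordinary hindered alkyl aroate. The second portion of base then generates, in equilibrium, the enolate at the acetyl methyl group, which attacks the methyl ester in a 6-exo-trig Claisen closure (bond C5'–C6') and expels methoxide; every other ester carbonyl could only be reached through a four- or seven-membered transition state. Irreversible formation of the dione enolate of 14 drives the sequence and consumes the methoxide, so exchange at the benzyl ester should stay marginal. C1', C2' and C3' become sp3 stereocentres without control (C3' is epimerizable), and 14 is carried as the mixture because step 10 flattens all three. The step needs attack at the enoate β-carbon and the methyl ester and not at the aroyl carbonyl: the benzyloxy and methyl groups ortho to that carbonyl shield it, the enolate of 12 is a soft carbon nucleophile, and free tert-butoxide is added only after the enol ester has been consumed. Shift of the aroyl group to O6' is uphill because it would trade a stabilized dione enolate for an alkoxide.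

Step 10
Reactants: 14 benzyl 5-[2-(benzyloxy)-3-(1,3-dioxolan-2-yl)-4-methoxy-6-methylbenzoyloxy]-6-methyl-2,4-dioxocyclohexane-1-carboxylate
Product: 16 benzyl 5-[2-(benzyloxy)-3-(1,3-dioxolan-2-yl)-4-methoxy-6-methylbenzoyloxy]-2,4-dihydroxy-6-methylbenzoate, via bromo dione 15 (not isolated)
Conditions: KOC(CH3)3 (1.0 equiv), DMF, 0 °C; Br2 (1.0 equiv, as DMF solution); then 70 °C; pour into cold aq. NaHCO3
Reagents that add atoms: none
Why: bromination–dehydrobromination aromatization of a 2,4-dioxocyclohexanecarboxylate, the standard passage from dihydroorsellinates to orsellinates. The enolate takes up bromine at C5' to give 15; positive bromine is transferable between the enol carbons, and loss of HBr across C2'–C3' from the C3' bromide followed by enolization should give 16. The dioxolane opens only reversibly in the anhydrous acidic medium and is neutralized before it meets water; the crude potassium enolate from step 9 can be used directly.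

Step 11
Reactants: 16 benzyl 5-[2-(benzyloxy)-3-(1,3-dioxolan-2-yl)-4-methoxy-6-methylbenzoyloxy]-2,4-dihydroxy-6-methylbenzoate
Product: 18 benzyl 5-[2-(benzyloxy)-3-formyl-4-methoxy-6-methylbenzoyloxy]-3-formyl-2,4-dihydroxy-6-methylbenzoate, via formylated acetal 17 (not isolated)
Conditions: MgCl2, Et3N, (CH2O)n, THF, reflux; then 1 M HCl, THF, 25 °C
Reagents that add atoms: formaldehyde (as paraformaldehyde), C=O; water, O
Why: Casnati–Skattebøl ortho-formylation at C5', the only free carbon of ring B and ortho to both phenoxides; ring A has no free phenol and stays untouched. Under base the aroyl group should stay on O1', because the free O6' phenoxide is para to the ester and is the more stabilized one. The acidic work-up then hydrolyses the acetal at a stage where ring B has no nucleophilic carbon left.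

Step 12
Reactants: 18 benzyl 5-[2-(benzyloxy)-3-formyl-4-methoxy-6-methylbenzoyloxy]-3-formyl-2,4-dihydroxy-6-methylbenzoate
Product: 19 3-formyl-5-(3-formyl-2-hydroxy-4-methoxy-6-methylbenzoyloxy)-2,4-dihydroxy-6-methylbenzoic acid
Conditions: H2 (1 atm), 10% Pd/C, EtOAc, 25 °C; stop after two equivalents of H2
Reagents that add atoms: none
Why: hydrogenolysis of one benzyl ether and one benzyl ester over palladium. Both formyl groups are hydrogen-bonded to ortho hydroxyls on electron-rich rings and should be slow to reduce at 1 atm; the hindered aryl ester is inert.

## Compound list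

1 | methyl orsellinate (methyl 2,4-dihydroxy-6-methylbenzoate) | COC(=O)c1c(C)cc(O)cc1O | starting material
2 | methyl 2-hydroxy-4-methoxy-6-methylbenzoate | COC(=O)c1c(C)cc(OC)cc1O | intermediate
3 | methyl 3-formyl-2-hydroxy-4-methoxy-6-methylbenzoate | COC(=O)c1c(C)cc(OC)c(C=O)c1O | intermediate
4 | methyl 2-(benzyloxy)-3-formyl-4-methoxy-6-methylbenzoate | COC(=O)c1c(C)cc(OC)c(C=O)c1OCc1ccccc1 | intermediate
5 | methyl 2-(benzyloxy)-3-(1,3-dioxolan-2-yl)-4-methoxy-6-methylbenzoate | COC(=O)c1c(C)cc(OC)c(C2OCCO2)c1OCc1ccccc1 | intermediate
6 | potassium 2-(benzyloxy)-3-(1,3-dioxolan-2-yl)-4-methoxy-6-methylbenzoate | [K+].[O-]C(=O)c1c(C)cc(OC)c(C2OCCO2)c1OCc1ccccc1 | intermediate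
7 | methyl 2-chloroacetoacetate (methyl 2-chloro-3-oxobutanoate) | CC(=O)C(Cl)C(=O)OC | starting material
8 | methyl 2-[2-(benzyloxy)-3-(1,3-dioxolan-2-yl)-4-methoxy-6-methylbenzoyloxy]-3-oxobutanoate (racemic) | CC(=O)C(OC(=O)c1c(C)cc(OC)c(C2OCCO2)c1OCc1ccccc1)C(=O)OC | intermediate
9 | methyl 2-[2-(benzyloxy)-3-(1,3-dioxolan-2-yl)-4-methoxy-6-methylbenzoyloxy]-3-hydroxybutanoate (diastereomer mixture, racemic) | CC(O)C(OC(=O)c1c(C)cc(OC)c(C2OCCO2)c1OCc1ccccc1)C(=O)OC | intermediate
10 | methyl 2-[2-(benzyloxy)-3-(1,3-dioxolan-2-yl)-4-methoxy-6-methylbenzoyloxy]-3-(methylsulfonyloxy)butanoate (diastereomer mixture) | CC(OS(C)(=O)=O)C(OC(=O)c1c(C)cc(OC)c(C2OCCO2)c1OCc1ccccc1)C(=O)OC | intermediate (not isolated)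
11 | methyl 2-[2-(benzyloxy)-3-(1,3-dioxolan-2-yl)-4-methoxy-6-methylbenzoyloxy]but-2-enoate (E/Z mixture) | CC=C(OC(=O)c1c(C)cc(OC)c(C2OCCO2)c1OCc1ccccc1)C(=O)OC | intermediate
12 | benzyl acetoacetate (benzyl 3-oxobutanoate) | CC(=O)CC(=O)OCc1ccccc1 | starting material
13 | 1-benzyl 5-methyl 2-acetyl-4-[2-(benzyloxy)-3-(1,3-dioxolan-2-yl)-4-methoxy-6-methylbenzoyloxy]-3-methylpentanedioate (diastereomer mixture) | CC(=O)C(C(=O)OCc1ccccc1)C(C)C(OC(=O)c1c(C)cc(OC)c(C2OCCO2)c1OCc1ccccc1)C(=O)OC | intermediate (not isolated)
14 | benzyl 5-[2-(benzyloxy)-3-(1,3-dioxolan-2-yl)-4-methoxy-6-methylbenzoyloxy]-6-methyl-2,4-dioxocyclohexane-1-carboxylate (diastereomer mixture) | CC1C(OC(=O)c2c(C)cc(OC)c(C3OCCO3)c2OCc2ccccc2)C(=O)CC(=O)C1C(=O)OCc1ccccc1 | intermediate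
15 | benzyl 5-[2-(benzyloxy)-3-(1,3-dioxolan-2-yl)-4-methoxy-6-methylbenzoyloxy]-3-bromo-6-methyl-2,4-dioxocyclohexane-1-carboxylate (diastereomer mixture) | CC1C(OC(=O)c2c(C)cc(OC)c(C3OCCO3)c2OCc2ccccc2)C(=O)C(Br)C(=O)C1C(=O)OCc1ccccc1 | intermediate (not isolated)
16 | benzyl 5-[2-(benzyloxy)-3-(1,3-dioxolan-2-yl)-4-methoxy-6-methylbenzoyloxy]-2,4-dihydroxy-6-methylbenzoate | Cc1c(OC(=O)c2c(C)cc(OC)c(C3OCCO3)c2OCc2ccccc2)c(O)cc(O)c1C(=O)OCc1ccccc1 | intermediate
17 | benzyl 5-[2-(benzyloxy)-3-(1,3-dioxolan-2-yl)-4-methoxy-6-methylbenzoyloxy]-3-formyl-2,4-dihydroxy-6-methylbenzoate | Cc1c(OC(=O)c2c(C)cc(OC)c(C3OCCO3)c2OCc2ccccc2)c(O)c(C=O)c(O)c1C(=O)OCc1ccccc1 | intermediate (not isolated)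
18 | benzyl 5-[2-(benzyloxy)-3-formyl-4-methoxy-6-methylbenzoyloxy]-3-formyl-2,4-dihydroxy-6-methylbenzoate | Cc1c(OC(=O)c2c(C)cc(OC)c(C=O)c2OCc2ccccc2)c(O)c(C=O)c(O)c1C(=O)OCc1ccccc1 | intermediate
19 | 3-formyl-5-(3-formyl-2-hydroxy-4-methoxy-6-methylbenzoyloxy)-2,4-dihydroxy-6-methylbenzoic acid | COc1cc(C)c(C(=O)Oc2c(C)c(C(=O)O)c(O)c(C=O)c2O)c(O)c1C=O | target

## Step count and least certain steps

Total: 12 steps. Longest linear sequence: 12 steps (1 to 19); 7 and 12 are purchased and enter in steps 6 and 9.

**Step 9 (key step).** The most likely failure is slow conjugate addition to the β-methyl, α-acyloxy enoate. That would give time for transfer of the aroyl group from the enol ester to an alkoxide or enolate oxygen, and for alkoxide exchange at the benzyl ester during the hot Claisen phase. Fallback: the two bond formations are separated. Starting from 11 and 12, the Michael addition is run with a catalytic weak base (Cs2CO3, 0.1 equiv, MeCN, 25 °C), so that no stoichiometric alkoxide ever meets the enol ester, and 13 is isolated. The ring is then closed through the preformed dianion of 13 (LiN(SiMe3)2, 2.2 equiv, THF, −78 to 0 °C, Dieckmann-type acylation at the terminal carbon), which rejoins the route at 14. This changes the ring closure from a thermodynamic alkoxide equilibrium to kinetic dianion chemistry and makes no new compound.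

**Step 10.** The most likely failures are electrophilic bromination of the electron-rich ring A at C5 during the thermal phase, stalling at the C5' bromide, or acid-induced opening of the acetal followed by condensation of the ring A aldehyde carbon with the dione. Fallback: a halogen-free and acid-free Saegusa–Ito dehydrogenation. Starting from 14, silylation (Me3SiCl, Et3N, MeCN) should give benzyl 5-[2-(benzyloxy)-3-(1,3-dioxolan-2-yl)-4-methoxy-6-methylbenzoyloxy]-6-methyl-2,4-bis(trimethylsilyloxy)cyclohexa-1,3-diene-1-carboxylate F1. Pd(OAc)2 (1.05 equiv, MeCN, 25 °C) would then palladate C3'; β-hydride loss from C2' reduces divalent palladium to zerovalent palladium, and enolization with mild aqueous desilylation returns the route at 16.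

**Step 11.** The most likely failure is sluggish hydroxymethylation of a ring B that is deactivated by the ester and the acyloxy group, with base-induced cleavage of the aryl ester becoming competitive at reflux. Fallback: a Rieche formylation, electrophilic and acidic. Starting from 16, Cl2CHOMe and TiCl4 (CH2Cl2, −20 °C) followed by aqueous HCl should formylate C5' through the titanium phenoxide and open the acetal in the same operation, rejoining the route at 18. If the Lewis acid also removes the ring A benzyl ether, the product is benzyl 3-formyl-5-(3-formyl-2-hydroxy-4-methoxy-6-methylbenzoyloxy)-2,4-dihydroxy-6-methylbenzoate F2, which step 12 converts to 19 just as it does 18.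

**Step 5.** The most likely failure is incomplete dealkylation of the hindered methyl ester, or carry-over of excess silanolate that then consumes 7. Fallback: the order of events is changed so that hydrolysis precedes acetalization. Starting from 4, KOH in aqueous DMSO (80 °C) with an ordinary acidic work-up (no acetal is present yet) should give 2-(benzyloxy)-3-formyl-4-methoxy-6-methylbenzoic acid F3. Acetalization of F3 (ethylene glycol, TsOH cat., PhMe, Dean–Stark; the di-ortho-substituted acid does not esterify) gives 2-(benzyloxy)-3-(1,3-dioxolan-2-yl)-4-methoxy-6-methylbenzoic acid F4 in solution. Adding KOC(CH3)3 (1.0 equiv) before any contact with water rejoins the route at 6.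

**Step 2.** The most likely failure is low conversion, because the phenoxide is chelated by the ortho ester and is a poor nucleophile toward formaldehyde. Fallback: formylation and methylation are exchanged. Starting from 1, Rieche formylation (Cl2CHOMe, TiCl4, CH2Cl2, 0 °C) at C3, the carbon between the two hydroxyls, should give methyl 3-formyl-2,4-dihydroxy-6-methylbenzoate F5 (a C5 isomer may have to be removed). Selective methylation of the C4 hydroxyl (MeI, K2CO3, acetone; the C2 hydroxyl is locked between two hydrogen-bond acceptors) rejoins the route at 3.

## Further compounds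

F0 | step 9 | none | none
F1 | step 10 | benzyl 5-[2-(benzyloxy)-3-(1,3-dioxolan-2-yl)-4-methoxy-6-methylbenzoyloxy]-6-methyl-2,4-bis(trimethylsilyloxy)cyclohexa-1,3-diene-1-carboxylate | CC1C(OC(=O)c2c(C)cc(OC)c(C3OCCO3)c2OCc2ccccc2)C(O[Si](C)(C)C)=CC(O[Si](C)(C)C)=C1C(=O)OCc1ccccc1
F2 | step 11 | benzyl 3-formyl-5-(3-formyl-2-hydroxy-4-methoxy-6-methylbenzoyloxy)-2,4-dihydroxy-6-methylbenzoate | Cc1c(OC(=O)c2c(C)cc(OC)c(C=O)c2O)c(O)c(C=O)c(O)c1C(=O)OCc1ccccc1
F3 | step 5 | 2-(benzyloxy)-3-formyl-4-methoxy-6-methylbenzoic acid | OC(=O)c1c(C)cc(OC)c(C=O)c1OCc1ccccc1
F4 | step 5 | 2-(benzyloxy)-3-(1,3-dioxolan-2-yl)-4-methoxy-6-methylbenzoic acid | OC(=O)c1c(C)cc(OC)c(C2OCCO2)c1OCc1ccccc1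
F5 | step 2 | methyl 3-formyl-2,4-dihydroxy-6-methylbenzoate | COC(=O)c1c(C)cc(O)c(C=O)c1O
A1 | alternative 1 | tert-butyl 4,6-bis(benzyloxy)-3-hydroxy-2-methylbenzoate | Cc1c(O)c(OCc2ccccc2)cc(OCc2ccccc2)c1C(=O)OC(C)(C)C
A2 | alternative 1 | 4,6-bis(benzyloxy)-3-(tert-butoxycarbonyl)-2-methylphenyl 5-diazo-3-methyl-4-oxopent-2-enoate | [N-]=[N+]=CC(=O)C(C)=CC(=O)Oc1c(C)c(C(=O)OC(C)(C)C)c(OCc2ccccc2)cc1OCc1ccccc1
A3 | alternative 1 | (3,3-diethoxyprop-1-ynyloxy)triisopropylsilane | CCOC(OCC)C#CO[Si](C(C)C)(C(C)C)C(C)C
A4 | alternative 1 | 4,6-bis(benzyloxy)-3-(tert-butoxycarbonyl)-2-methylphenyl 3-(diethoxymethyl)-2-hydroxy-6-methyl-4-(triisopropylsilyloxy)benzoate | CCOC(OCC)c1c(O)c(C(=O)Oc2c(C)c(C(=O)OC(C)(C)C)c(OCc3ccccc3)cc2OCc2ccccc2)c(C)cc1O[Si](C(C)C)(C(C)C)C(C)C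
A5 | alternative 2 | 4-methoxy-2,4-bis(trimethylsilyloxy)buta-1,3-dien-1-yl 2-(benzyloxy)-3-(dimethoxymethyl)-4-methoxy-6-methylbenzoate | COC(O[Si](C)(C)C)=CC(O[Si](C)(C)C)=COC(=O)c1c(C)cc(OC)c(C(OC)OC)c1OCc1ccccc1
A6 | alternative 2 | benzyl but-2-ynoate | CC#CC(=O)OCc1ccccc1
A7 | alternative 2 | benzyl 5-[2-(benzyloxy)-3-(dimethoxymethyl)-4-methoxy-6-methylbenzoyloxy]-2,4-dihydroxy-6-methylbenzoate | O=C(OCc1ccccc1)c1c(C)c(OC(=O)c2c(C)cc(OC)c(C(OC)OC)c2OCc2ccccc2)c(O)cc1O
A8 | alternative 3 | 4,6-bis(benzyloxy)-3-(tert-butoxycarbonyl)-2-methylphenyl 3,5,7-trioxooctanoate | CC(=O)CC(=O)CC(=O)CC(=O)Oc1c(C)c(C(=O)OC(C)(C)C)c(OCc2ccccc2)cc1OCc1ccccc1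
A9 | alternative 3 | 4,6-bis(benzyloxy)-3-(tert-butoxycarbonyl)-2-methylphenyl 2,4-dihydroxy-6-methylbenzoate | Cc1cc(O)cc(O)c1C(=O)Oc1c(C)c(C(=O)OC(C)(C)C)c(OCc2ccccc2)cc1OCc1ccccc1
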